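The route rests on cutting the upper chroman at C3–C4 and O1–C2. In that ring the array O1–C8a–C4a–C4, whose doubly benzylic C4 is para-related to the 7-oxygen and bears the central aryl ring, is a masked ortho-quinone methide, while C2–C3(aryl) is an arylacetaldehyde. A chiral secondary amine unites them in one flask: enamine addition forms C3–C4, sets both upper stereocentres trans, and hemiacetalisation closes the pyran ring. The precursor is a 2-[aryl(tosyl)methyl]phenol whose aryl group is the complete lower isoflavan, made enantiopure by an Evans alkylation and joined through a bromine placed at C5' of its ring B.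

Key step: step 18

Remark: the SMILES is read as 3R in the lower isoflavan and 3R,4S (trans) in the upper chroman; "(3R)-7,2'-di-O-benzylvestitol-5'-yl" denotes the 4-benzyloxy-5-[(3R)-7-benzyloxychroman-3-yl]-2-methoxyphenyl group; the carbinol carbon of 20 and 21, the sulfonyl carbon of 22 and C2 of lactol 30 are carried as epimer mixtures because each is later planarised or becomes CH2.

Step 1
Reactants: 1 paeonol (1-(2-hydroxy-4-methoxyphenyl)ethanone)
Product: 2 1-(2-benzyloxy-4-methoxyphenyl)ethanone
Conditions: BnBr, K2CO3, KI (cat.), DMF, 60 °C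
Reagents that add atoms: benzyl bromide BrCc1ccccc1
Why: Williamson ether synthesis, in which the carbonate deprotonates the hydrogen-bonded ortho-hydroxy group and the phenoxide is benzylated on oxygen, gentle heating being needed only because of chelation to the ketone.

Step 2
Reactants: 2 1-(2-benzyloxy-4-methoxyphenyl)ethanone
Product: 4 2-(2-benzyloxy-4-methoxyphenyl)acetic acid, via thiomorpholide 3 (not isolated)
Conditions: S8, morpholine, 130 °C; then NaOH, EtOH/H2O, reflux; then aq. HCl
Reagents that add atoms: sodium hydroxide [Na+].[OH-]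
Why: Willgerodt–Kindler reaction, which moves the oxidation level of the aryl methyl ketone to the terminal carbon as thiomorpholide 3, followed by alkaline hydrolysis to the arylacetic acid; the benzyl and methyl ethers are inert to sulfur, amine and hydroxide.

Step 3
Reactants: 4 2-(2-benzyloxy-4-methoxyphenyl)acetic acid
Product: 5 2-(2-benzyloxy-5-bromo-4-methoxyphenyl)acetic acid
Conditions: NBS, MeCN, 0 °C to rt
Reagents that add atoms: N-bromosuccinimide O=C1CCC(=O)N1Br
Why: Electrophilic aromatic bromination, expected at C5 only because it is para to the benzyloxy group, ortho to the methoxy group and unhindered (C3 lies between two alkoxy groups, C6 is meta to both), which fixes the later linkage site on ring B.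

Step 4
Reactants: 5 2-(2-benzyloxy-5-bromo-4-methoxyphenyl)acetic acid; 6 (R)-4-benzyl-2-oxazolidinone
Product: 8 (R)-4-benzyl-3-[2-(2-benzyloxy-5-bromo-4-methoxyphenyl)acetyl]oxazolidin-2-one, via mixed anhydride 7 (not isolated)
Conditions: t-BuCOCl, Et3N, THF, −20 °C; then LiCl, 6, −20 °C to rt
Reagents that add atoms: none
Why: N-acylation of the auxiliary through the mixed pivalic anhydride, the lithium-activated oxazolidinone attacking the less hindered arylacetyl carbonyl without any strong base that could touch the aryl bromide.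

Step 5
Reactants: 9 4-benzyloxy-2-hydroxybenzaldehyde
Product: 10 4-benzyloxy-2-(methoxymethoxy)benzaldehyde
Conditions: MeOCH2Cl, i-Pr2NEt, CH2Cl2, 0 °C to rt
Reagents that add atoms: chloromethyl methyl ether COCCl
Why: O-alkylation of the phenol to its methoxymethyl acetal, a group that survives enolate, hydride and phosphine chemistry and is later removed by mild acid.

Step 6
Reactants: 10 4-benzyloxy-2-(methoxymethoxy)benzaldehyde
Product: 11 [4-benzyloxy-2-(methoxymethoxy)phenyl]methanol
Conditions: NaBH4, MeOH, 0 °C
Reagents that add atoms: none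
Why: Borohydride reduction of the aryl aldehyde to the benzyl alcohol, which leaves acetal and benzyl ether untouched.

Step 7
Reactants: 11 [4-benzyloxy-2-(methoxymethoxy)phenyl]methanol
Product: 12 4-benzyloxy-1-(bromomethyl)-2-(methoxymethoxy)benzene
Conditions: CBr4, PPh3, CH2Cl2, 0 °C (used at once)
Reagents that add atoms: carbon tetrabromide BrC(Br)(Br)Br
Why: Appel reaction, in which bromide displaces the alkoxyphosphonium ion under neutral conditions that spare the acid-labile acetal; the electron-rich benzyl bromide is carried on without storage.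

Step 8
Reactants: 8 (R)-4-benzyl-3-[2-(2-benzyloxy-5-bromo-4-methoxyphenyl)acetyl]oxazolidin-2-one; 12 4-benzyloxy-1-(bromomethyl)-2-(methoxymethoxy)benzene
Product: 14 (R)-4-benzyl-3-[(2R)-2-(2-benzyloxy-5-bromo-4-methoxyphenyl)-3-(4-benzyloxy-2-(methoxymethoxy)phenyl)propanoyl]oxazolidin-2-one, via sodium enolate 13 (not isolated)
Conditions: NaN(SiMe3)2, THF, −78 °C; then 12, −78 to −40 °C; AcOH quench at −78 °C
Reagents that add atoms: none
Why: Evans asymmetric alkylation, in which the chelated Z-enolate 13 is benzylated on the face opposite the 4-benzyl group of the (R)-auxiliary, setting the new centre R (the later C3 of the lower isoflavan); the cold acidic quench protects the acidic alpha-aryl centre from epimerisation.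

Step 9
Reactants: 14 the alkylated imide
Product: 16 5-benzyloxy-2-[(2R)-2-(2-benzyloxy-5-bromo-4-methoxyphenyl)-3-hydroxypropyl]phenol, via MOM alcohol 15 (not isolated)
Conditions: LiBH4, MeOH (2 equiv), THF, 0 °C to rt; then HCl (3 M in MeOH), 40 °C
Reagents that add atoms: none
Why: Reductive cleavage of the imide at the exocyclic carbonyl gives primary alcohol 15 with the stereocentre no longer enolisable, and acetal methanolysis in the same flask then removes the methoxymethyl group as dimethoxymethane while aryl bromide and benzyl ethers persist.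

Step 10
Reactants: 16 5-benzyloxy-2-[(2R)-2-(2-benzyloxy-5-bromo-4-methoxyphenyl)-3-hydroxypropyl]phenol
Product: 17 (3R)-7,2'-di-O-benzyl-5'-bromovestitol [(3R)-7-benzyloxy-3-(2-benzyloxy-5-bromo-4-methoxyphenyl)chromane]
Conditions: PPh3, DIAD, THF, 0 °C to rt
Reagents that add atoms: none
Why: Intramolecular Mitsunobu etherification, the phenol displacing the activated primary hydroxyl in a 6-exo-tet closure of the lower pyran ring; substitution occurs at CH2, so the adjacent R centre is untouched.

Step 11
Reactants: 9 4-benzyloxy-2-hydroxybenzaldehyde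
Product: 18 2-allyloxy-4-benzyloxybenzaldehyde
Conditions: allyl bromide, K2CO3, DMF, rt
Reagents that add atoms: allyl bromide C=CCBr
Why: Williamson allylation of the phenol; allyl is chosen for the upper ring A because it can later be removed under neutral conditions next to an acid-labile benzhydrol.

Step 12
Reactants: 17 (3R)-7,2'-di-O-benzyl-5'-bromovestitol; 18 2-allyloxy-4-benzyloxybenzaldehyde
Product: 20 (2-allyloxy-4-benzyloxyphenyl)[(3R)-7,2'-di-O-benzylvestitol-5'-yl]methanol, via aryllithium 19 (not isolated)
Conditions: n-BuLi, THF, −78 °C; then 18, −78 to −40 °C; aq. NH4Cl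
Reagents that add atoms: none
Why: Bromine–lithium exchange places the carbanion at the carbon fixed in step 3, and 1,2-addition to the aldehyde joins the two halves; at −78 °C exchange outruns any attack on the benzyl ethers, and the unselective carbinol centre is planarised later.

Step 13
Reactants: 20 (2-allyloxy-4-benzyloxyphenyl)[(3R)-7,2'-di-O-benzylvestitol-5'-yl]methanol
Product: 22 5-benzyloxy-2-{[(3R)-7,2'-di-O-benzylvestitol-5'-yl](tosyl)methyl}phenol, via hydroxybenzhydrol 21 (not isolated)
Conditions: Pd(PPh3)4 (3 mol %), p-TolSO2Na, THF/MeOH, rt; then evaporation, p-TolSO2H (3 equiv), CH2Cl2, rt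
Reagents that add atoms: p-toluenesulfinic acid Cc1ccc(S(=O)O)cc1
Why: Tsuji–Trost deallylation (zerovalent palladium transfers the allyl group from the aryl ether to sulfinate through a pi-allylpalladium complex) frees phenol 21 under neutral conditions, and sulfinic acid then replaces the doubly donor-stabilised benzhydryl hydroxyl by an SN1 substitution in which sulfinate traps the cation on sulfur faster than the arene rings can.

Step 14
Reactants: 23 syringol (2,6-dimethoxyphenol)
Product: 24 2-benzyloxy-1,3-dimethoxybenzene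
Conditions: BnBr, K2CO3, DMF, rt
Reagents that add atoms: benzyl bromide BrCc1ccccc1
Why: Williamson benzylation of the flanked but acidic phenol.

Step 15
Reactants: 24 2-benzyloxy-1,3-dimethoxybenzene
Product: 26 3-benzyloxy-2,4-dimethoxybenzaldehyde, via iminium chloride 25 (not isolated)
Conditions: POCl3, DMF, 80 °C; then H2O
Reagents that add atoms: N,N-dimethylformamide CN(C)C=O; water O
Why: Vilsmeier–Haack formylation, the chloroiminium ion attacking C4 (ortho to one methoxy group, para to the other) as in other pyrogallol triethers, under conditions free of strong Lewis acids such as TiCl4 that cleave benzyl ethers flanked by methoxy groups.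

Step 16
Reactants: 26 3-benzyloxy-2,4-dimethoxybenzaldehyde
Product: 27 2-benzyloxy-1,3-dimethoxy-4-(2-methoxyethenyl)benzene (E/Z mixture)
Conditions: Ph3P(CH2OMe)Cl, KOtBu, THF, 0 °C to rt
Reagents that add atoms: (methoxymethyl)triphenylphosphonium chloride COC[P+](c1ccccc1)(c1ccccc1)c1ccccc1.[Cl-]
Why: Wittig reaction with the methoxymethylene ylide, which gives a storable enol ether as the one-carbon-homologated aldehyde equivalent, either alkene isomer serving equally.

Step 17
Reactants: 27 2-benzyloxy-1,3-dimethoxy-4-(2-methoxyethenyl)benzene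
Product: 28 2-(3-benzyloxy-2,4-dimethoxyphenyl)acetaldehyde
Conditions: HCl (2 M aq.), THF, 40 °C (used at once)
Reagents that add atoms: water O
Why: Acid-catalysed enol ether hydrolysis (protonation at carbon, hydration of the oxocarbenium ion, loss of methanol) gives the arylacetaldehyde, used immediately because it is prone to aldol self-condensation.

Step 18
Reactants: 22 5-benzyloxy-2-{[(3R)-7,2'-di-O-benzylvestitol-5'-yl](tosyl)methyl}phenol; 28 2-(3-benzyloxy-2,4-dimethoxyphenyl)acetaldehyde
Product: 31 5-benzyloxy-2-{(1S,2R)-2-(3-benzyloxy-2,4-dimethoxyphenyl)-3-hydroxy-1-[(3R)-7,2'-di-O-benzylvestitol-5'-yl]propyl}phenol, via o-quinone methide 29 (not isolated), via lactol 30 (not isolated)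
Conditions: 28 (2.5 equiv), (R)-2-[diphenyl(trimethylsilyloxy)methyl]pyrrolidine (20 mol %), Na2CO3, CH2Cl2/H2O, 0 °C to rt; then MeOH, NaBH4, 0 °C
Reagents that add atoms: none
Why: Carbonate deprotonates the phenol of 22, sulfinate leaves and the E-configured o-quinone methide 29 forms (eased by the para benzyloxy group and the alkoxy-substituted aryl on the methide carbon), while the amine condenses with 28 to its E-enamine, whose nucleophilic carbon adds to the methide carbon to make the C3–C4 bond and restore the aromatic phenoxide; hydrolysis of the iminium ion returns the catalyst. The closest known reaction type is the aminocatalytic Michael addition–hemiacetalisation of aldehydes with o-quinone methides released from 2-(1-sulfonylalkyl)phenols to give trans-3,4-disubstituted chroman-2-ols, applied here to an arylacetaldehyde donor and a strongly donor-stabilised diaryl methide, the least tested members of that class. The upper pyran ring closes by 6-exo-trig addition of the phenol oxygen to the aldehyde carbon (O1–C2) to give lactol 30 as an anomer mixture, and NaBH4 added to the same flask reduces its open hydroxy-aldehyde form so that the stable phenol–primary alcohol 31 is isolated. C3 (R) is controlled by the catalyst, whose diphenyl(silyloxy)methyl group shields one face of the s-trans E-enamine, and C4 (S) by the synclinal (syn-Michael) approach of the E-methide to the open face, which corresponds to the trans ring relation. The step needs enamine-face selectivity and syn topicity: the (R)-catalyst is assigned by analogy with the syn-selective enamine Michael model and should be verified on a model methide, trans is also the thermodynamic arrangement at the enolisable C3 of the lactol, C4 cannot epimerise, the methide carbon is the only electrophilic site so that no ring-A versus ring-B regiochemistry arises, and the remote lower centre is not expected to interfere.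

Step 19
Reactants: 31 the phenol–primary alcohol from step 18
Product: 32 (3R,4S)-7-benzyloxy-3-(3-benzyloxy-2,4-dimethoxyphenyl)-4-[(3R)-7,2'-di-O-benzylvestitol-5'-yl]chromane
Conditions: PPh3, DIAD, THF, 0 °C to rt
Reagents that add atoms: none
Why: Mitsunobu etherification, the phenol oxygen displacing the activated primary hydroxyl in a 6-exo-tet closure that re-forms the upper pyran ring at C2 without touching C3 or C4.

Step 20
Reactants: 32 the tetra-O-benzyl ether
Product: 33 CNP0202416.1, (3R,4S)-3-(3-hydroxy-2,4-dimethoxyphenyl)-4-{4-hydroxy-5-[(3R)-7-hydroxychroman-3-yl]-2-methoxyphenyl}chroman-7-ol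
Conditions: H2 (1 atm), 10% Pd/C, THF/MeOH, rt
Reagents that add atoms: none
Why: Catalytic hydrogenolysis of the four benzyl aryl ethers; the chroman C–O bonds are not benzylic at oxygen and the triaryl-substituted C4–H and the other stereocentres are not affected.

Compound list
1 | paeonol, 1-(2-hydroxy-4-methoxyphenyl)ethanone | CC(=O)c1ccc(OC)cc1O | starting material
2 | 1-(2-benzyloxy-4-methoxyphenyl)ethanone | CC(=O)c1ccc(OC)cc1OCc1ccccc1 | intermediate
3 | 2-(2-benzyloxy-4-methoxyphenyl)-1-(morpholin-4-yl)ethanethione | COc1ccc(CC(=S)N2CCOCC2)c(OCc2ccccc2)c1 | intermediate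
4 | 2-(2-benzyloxy-4-methoxyphenyl)acetic acid | COc1ccc(CC(=O)O)c(OCc2ccccc2)c1 | intermediate
5 | 2-(2-benzyloxy-5-bromo-4-methoxyphenyl)acetic acid | COc1cc(OCc2ccccc2)c(CC(=O)O)cc1Br | intermediate
6 | (R)-4-benzyl-2-oxazolidinone | O=C1N[C@H](Cc2ccccc2)CO1 | starting material
7 | 2-(2-benzyloxy-5-bromo-4-methoxyphenyl)acetic pivalic anhydride | COc1cc(OCc2ccccc2)c(CC(=O)OC(=O)C(C)(C)C)cc1Br | intermediate
8 | (R)-4-benzyl-3-[2-(2-benzyloxy-5-bromo-4-methoxyphenyl)acetyl]oxazolidin-2-one | O=C(Cc1cc(Br)c(OC)cc1OCc1ccccc1)N1[C@H](Cc2ccccc2)COC1=O | intermediate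
9 | 4-benzyloxy-2-hydroxybenzaldehyde | O=Cc1ccc(OCc2ccccc2)cc1O | starting material
10 | 4-benzyloxy-2-(methoxymethoxy)benzaldehyde | COCOc1cc(OCc2ccccc2)ccc1C=O | intermediate
11 | [4-benzyloxy-2-(methoxymethoxy)phenyl]methanol | COCOc1cc(OCc2ccccc2)ccc1CO | intermediate
12 | 4-benzyloxy-1-(bromomethyl)-2-(methoxymethoxy)benzene | COCOc1cc(OCc2ccccc2)ccc1CBr | intermediate
13 | sodium Z-enolate of 8 | [Na+].[O-]/C(=C\c1cc(Br)c(OC)cc1OCc1ccccc1)N1[C@H](Cc2ccccc2)COC1=O | intermediate
14 | (R)-4-benzyl-3-[(2R)-2-(2-benzyloxy-5-bromo-4-methoxyphenyl)-3-(4-benzyloxy-2-(methoxymethoxy)phenyl)propanoyl]oxazolidin-2-one | COc1cc(OCc2ccccc2)c([C@@H](Cc2ccc(OCc3ccccc3)cc2OCOC)C(=O)N2[C@H](Cc3ccccc3)COC2=O)cc1Br | intermediate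
15 | (2R)-2-(2-benzyloxy-5-bromo-4-methoxyphenyl)-3-[4-benzyloxy-2-(methoxymethoxy)phenyl]propan-1-ol | COc1cc(OCc2ccccc2)c([C@@H](Cc2ccc(OCc3ccccc3)cc2OCOC)CO)cc1Br | intermediate
16 | 5-benzyloxy-2-[(2R)-2-(2-benzyloxy-5-bromo-4-methoxyphenyl)-3-hydroxypropyl]phenol | COc1cc(OCc2ccccc2)c([C@@H](Cc2ccc(OCc3ccccc3)cc2O)CO)cc1Br | intermediate
17 | (3R)-7,2'-di-O-benzyl-5'-bromovestitol, (3R)-7-benzyloxy-3-(2-benzyloxy-5-bromo-4-methoxyphenyl)chromane | COc1cc(OCc2ccccc2)c([C@@H]2COc3cc(OCc4ccccc4)ccc3C2)cc1Br | intermediate
18 | 2-allyloxy-4-benzyloxybenzaldehyde | C=CCOc1cc(OCc2ccccc2)ccc1C=O | intermediate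
19 | [(3R)-7,2'-di-O-benzylvestitol-5'-yl]lithium | COc1cc(OCc2ccccc2)c([C@@H]2COc3cc(OCc4ccccc4)ccc3C2)cc1[Li] | intermediate
20 | (2-allyloxy-4-benzyloxyphenyl)[(3R)-7,2'-di-O-benzylvestitol-5'-yl]methanol, epimer mixture at the carbinol carbon | COc1cc(OCc2ccccc2)c([C@@H]2COc3cc(OCc4ccccc4)ccc3C2)cc1C(O)c1ccc(OCc2ccccc2)cc1OCC=C | intermediate
21 | 5-benzyloxy-2-{hydroxy[(3R)-7,2'-di-O-benzylvestitol-5'-yl]methyl}phenol, epimer mixture | COc1cc(OCc2ccccc2)c([C@@H]2COc3cc(OCc4ccccc4)ccc3C2)cc1C(O)c1ccc(OCc2ccccc2)cc1O | intermediate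
22 | 5-benzyloxy-2-{[(3R)-7,2'-di-O-benzylvestitol-5'-yl](tosyl)methyl}phenol, epimer mixture at the sulfonyl carbon | COc1cc(OCc2ccccc2)c([C@@H]2COc3cc(OCc4ccccc4)ccc3C2)cc1C(c1ccc(OCc2ccccc2)cc1O)S(=O)(=O)c1ccc(C)cc1 | intermediate
23 | syringol, 2,6-dimethoxyphenol | COc1cccc(OC)c1O | starting material
24 | 2-benzyloxy-1,3-dimethoxybenzene | COc1cccc(OC)c1OCc1ccccc1 | intermediate
25 | N-[(3-benzyloxy-2,4-dimethoxyphenyl)methylidene]-N-methylmethanaminium chloride | COc1ccc(C=[N+](C)C)c(OC)c1OCc1ccccc1.[Cl-] | intermediate
26 | 3-benzyloxy-2,4-dimethoxybenzaldehyde | COc1ccc(C=O)c(OC)c1OCc1ccccc1 | intermediate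
27 | 2-benzyloxy-1,3-dimethoxy-4-(2-methoxyethenyl)benzene, E/Z mixture | COC=Cc1ccc(OC)c(OCc2ccccc2)c1OC | intermediate
28 | 2-(3-benzyloxy-2,4-dimethoxyphenyl)acetaldehyde | COc1ccc(CC=O)c(OC)c1OCc1ccccc1 | intermediate
29 | (6E)-3-benzyloxy-6-{[(3R)-7,2'-di-O-benzylvestitol-5'-yl]methylidene}cyclohexa-2,4-dien-1-one | O=C1C=C(OCc2ccccc2)C=C/C1=C\c1cc([C@@H]2COc3cc(OCc4ccccc4)ccc3C2)c(OCc2ccccc2)cc1OC | intermediate
30 | (3R,4S)-7-benzyloxy-3-(3-benzyloxy-2,4-dimethoxyphenyl)-4-[(3R)-7,2'-di-O-benzylvestitol-5'-yl]chroman-2-ol, anomer mixture at C2 | COc1cc(OCc2ccccc2)c([C@@H]2COc3cc(OCc4ccccc4)ccc3C2)cc1[C@@H]1c2ccc(OCc3ccccc3)cc2OC(O)[C@H]1c1ccc(OC)c(OCc2ccccc2)c1OC | intermediate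
31 | 5-benzyloxy-2-{(1S,2R)-2-(3-benzyloxy-2,4-dimethoxyphenyl)-3-hydroxy-1-[(3R)-7,2'-di-O-benzylvestitol-5'-yl]propyl}phenol | COc1cc(OCc2ccccc2)c([C@@H]2COc3cc(OCc4ccccc4)ccc3C2)cc1[C@H](c1ccc(OCc2ccccc2)cc1O)[C@@H](CO)c1ccc(OC)c(OCc2ccccc2)c1OC | intermediate
32 | (3R,4S)-7-benzyloxy-3-(3-benzyloxy-2,4-dimethoxyphenyl)-4-[(3R)-7,2'-di-O-benzylvestitol-5'-yl]chromane | COc1cc(OCc2ccccc2)c([C@@H]2COc3cc(OCc4ccccc4)ccc3C2)cc1[C@@H]1c2ccc(OCc3ccccc3)cc2OC[C@H]1c1ccc(OC)c(OCc2ccccc2)c1OC | intermediate
33 | CNP0202416.1, (3R,4S)-3-(3-hydroxy-2,4-dimethoxyphenyl)-4-{4-hydroxy-5-[(3R)-7-hydroxychroman-3-yl]-2-methoxyphenyl}chroman-7-ol | COc1cc(O)c([C@@H]2COc3cc(O)ccc3C2)cc1[C@@H]1c2ccc(O)cc2OC[C@H]1c1ccc(OC)c(O)c1OC | target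

Total step count: 20 steps.
Longest linear sequence: 12 steps (1, 2, 3, 4, 8, 9, 10, 12, 13, 18, 19, 20, from paeonol).

Steps most likely to fail

Step 18. The donor-stabilised methide 29 may react too slowly with the conjugated and rather unreactive aryl enamine, so that aldol self-condensation of 28 or reversible amine addition to the methide takes over, or facial discrimination at the methide carbon may be poor. The fallback activates the methide with a chiral Brønsted acid instead of an amine. It sets out from hydroxybenzhydrol 21 (step 13 stopped after the palladium stage) and enol ether 27. In toluene, (R)-3,3'-bis(2,4,6-triisopropylphenyl)-1,1'-binaphthyl-2,2'-diyl hydrogen phosphate (10 mol %, enantiomer to be matched on a model) should dehydrate 21 to the methide held as a hydrogen-bonded ion pair with the phosphate. The enol ether then adds across it in an inverse-electron-demand hetero-Diels–Alder reaction (aryl-bearing alkene carbon to the methide carbon, phenol oxygen to the oxocarbenium carbon) to give the 2-methoxy-3,4-diarylchroman acetal F1. Dilute HCl in THF/H2O hydrolyses F1 to lactol 30, in which C3 can settle to the trans arrangement (a trace of DBU if needed). The route is rejoined at 30 with the NaBH4 stage of step 18.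

Step 13. During the acidic exchange the ionised benzhydryl centre may alkylate the electron-rich rings of a second molecule (Friedel–Crafts self-condensation), or the sulfinate may be lost again on isolation. The fallback installs no leaving group. Starting from hydroxybenzhydrol 21, the methide is generated by acid-promoted loss of water in the key-step flask itself: 21, aldehyde 28, the same amine and 4-nitrobenzoic acid (20 mol %) in place of Na2CO3. The enamine is a far better nucleophile than any arene ring and should intercept the methide as it forms. The sequence returns at lactol 30 and makes no new compound (F0).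

Step 8. The electron-rich benzyl bromide 12 may self-alkylate before it meets the enolate, or the acidic alpha-aryl centre of 14 may epimerise under the basic conditions. The fallback sets the centre by asymmetric hydrogenation and starts from acid 5 and aldehyde 10. Perkin condensation (Ac2O, Et3N, 110 °C) gives (E)-2-(2-benzyloxy-5-bromo-4-methoxyphenyl)-3-[4-benzyloxy-2-(methoxymethoxy)phenyl]acrylic acid F2. Hydrogenation with a cationic iridium complex [Ir(cod)(L)]{B[C6H3(CF3)2]4} (L = chiral spiro phosphine–oxazoline, enantiomer chosen for the R acid; H2, Et3N, MeOH), a method established for alpha-aryl cinnamic acids, should give (2R)-2-(2-benzyloxy-5-bromo-4-methoxyphenyl)-3-[4-benzyloxy-2-(methoxymethoxy)phenyl]propanoic acid F3 without touching aryl bromide or benzyl ethers. BH3·SMe2 in THF reduces F3 to alcohol 15, where the route is rejoined at the acid stage of step 9.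

Further compounds
F1 | step 18 | (4S)-7-benzyloxy-3-(3-benzyloxy-2,4-dimethoxyphenyl)-2-methoxy-4-[(3R)-7,2'-di-O-benzylvestitol-5'-yl]chromane, mixture at C2 and C3 | COc1cc(OCc2ccccc2)c([C@@H]2COc3cc(OCc4ccccc4)ccc3C2)cc1[C@@H]1c2ccc(OCc3ccccc3)cc2OC(OC)C1c1ccc(OC)c(OCc2ccccc2)c1OC
F0 | step 13 | none | none
F2 | step 8 | (E)-2-(2-benzyloxy-5-bromo-4-methoxyphenyl)-3-[4-benzyloxy-2-(methoxymethoxy)phenyl]acrylic acid | OC(=O)/C(=C/c1ccc(OCc2ccccc2)cc1OCOC)c1cc(Br)c(OC)cc1OCc1ccccc1
F3 | step 8 | (2R)-2-(2-benzyloxy-5-bromo-4-methoxyphenyl)-3-[4-benzyloxy-2-(methoxymethoxy)phenyl]propanoic acid | COc1cc(OCc2ccccc2)c([C@@H](Cc2ccc(OCc3ccccc3)cc2OCOC)C(=O)O)cc1Br
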